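**Time and loading.** Time in these flasks seems to count in proportion to the loading of free catalyst, so test that on the two earlier runs before you reckon anything.

| flask | substrate | free catalyst | remark | time |
|---|---|---|---|---|
| east | 1.4 M | 0.013 mol% | run made earlier |  |
| north | 1.4 M | 0.093 mol% | run made earlier |  |
| alder | 1.4 M | 0.02 mol% |  | 5.0 min |
| larch | 1.4 M | 0.04 mol% |  | 5.0 min |
| maple | 1.4 M | 0.08 mol% |  | 5.0 min |
| ash | 1.4 M | 0.15 mol% |  | 5.0 min |

| run | time / min | target / % | isomer of the product / % | substrate / % |
|---|---|---|---|---|
| east | 0.200 | 3.4 | 0 | 96.6 |
| east | 0.500 | 10.0 | 0 | 88.9 |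
| east | 1.00 | 20.3 | 1.5 | 80.8 |
| east | 1.50 | 30.9 | 0.5 | 67.5 |
| east | 2.00 | 41.7 | 3.4 | 58.0 |
| east | 3.00 | 62.5 | 5.8 | 35.5 |
| east | 4.00 | 71.3 | 10.6 | 14.8 |
| north | 0.250 | 36.7 | 1.8 | 62.1 |
| north | 0.417 | 58.5 | 6.1 | 37.3 |
| north | 0.667 | 64.5 | 33.2 | 0 |
| north | 1.00 | 34.6 | 64.2 | 0.9 |
| north | 1.50 | 33.3 | 64.6 | 0 |
| north | 2.50 | 34.0 | 64.9 | 0.3 |
| north | 4.00 | 35.5 | 65.4 | 0 |

(readings scatter by 1 percentage point)

- "hardly changes" means that all values lie within two and a half points (for a concentration: within two and a half percent of the largest)

- share of target in all that became target or isomer of the product for alder, larch, maple, ash, in this order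
- the shape of the row from first to last (rises all the way / rises, then falls / hardly changes / falls all the way / falls, then rises)

**The test.** East at 3.00 min and north at 0.417 min have nearly the same product of loading and time, their ratio being 1.01. They read substrate 35.5 % against 37.3 %, target 62.5 % against 58.5 % and isomer of the product 5.8 % against 6.1 %, so you may treat them as nearly one point on one course.

**Substrate ledger.** Substrate is the limiting reagent, so book where it goes. The first entry is substrate to target at a steady, zero-order pace: east lost 64.5 % in 3.00 min, which by my reckoning puts the run-out in alder at 3.02 min. The second entry, target to isomer of the product, is small at that stage, for east holds 5.8 % of isomer of the product at that reading. That entry then grows fast, and in north the growth is well on by the first reading of substrate at 0 %: between 0.417 min and 0.667 min isomer of the product climbs from 6.1 % to 33.2 %, and by 1.00 min target reads 34.6 %. The books close on a plateau, thermodynamic control as far as the readings show, where the share of target, s, reads 34.7 % over north's last readings.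

**Settling time.** Alder's settling time t_s, which is north's loading times north's first plateau time divided by alder's loading, comes to 4.65 min. That is shorter than the 5.0 min allowed, though by just 0.350 min. The other flasks carry more catalyst, so I commit to s across the row, which stays flat as long as alder's t_s stays below the run time.

**The forecast.** The forecast gives 35.5 %, 34.6 %, 34.6 % and 34.6 %, shape hardly changes, and adds “The main uncertainty is alder, because the relaxation rate is only a lower bound.”

**The result.** The flasks give 34.5 %, 34.5 %, 34.5 % and 34.5 %, shape hardly changes, and the scheme behind them is this:

    catalyst intermediate A ⇌ catalyst intermediate B (K = 0.750, k = 2400 s⁻¹)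
    substrate + free catalyst → catalyst intermediate A (k = 3900 L mol⁻¹ s⁻¹)
    target + free catalyst ⇌ isomer of the product + free catalyst, rate k3*[free catalyst]*[target] forward; the back reaction follows from the equilibrium constant (K = 1.90, k = 500 L mol⁻¹ s⁻¹)
    catalyst intermediate B ⇌ free catalyst + target (K = 5.30 M, k = 65.0 s⁻¹)

**Used again.** In alder at 5.0 min, the forward half-life of target to isomer of the product is 0.10 min, far shorter than the run. Alder at 2.50 min, still short of its t_s of 4.65 min, holds substrate 18.5 % and target 71.6 %. Larch has a t_s of 2.33 min, which is shorter than 2.50 min, and at that time larch already stands at target 34.5 % and isomer of the product 65.5 %.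

(All runs were computed with constants of no real substance, and the scatter is random.)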